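**Retrosynthetic overview**

1. Feature: in the 2H-chromene (ring A = benzo ring, ring B = pyran ring, ring C = catechol ring), C2 is a fully substituted, oxygen-bearing carbon carrying CH3, ring carbon C3 and side-chain carbon C1'. C3 and C1' can both come from vinyl groups, so C2 is prochiral in an aryl divinylcarbinyl ether and its configuration reduces to a choice between two enantiotopic vinyls.
2. Late disconnections: the three silyl ethers (fluoride); C6–CH2 (B-alkyl Suzuki–Miyaura of the aryl bromide with the borane of bis-silylated 2,3-dihydroxystyrene); C2'–C3' (B-alkyl Suzuki–Miyaura of the borane from the C2 vinyl with the (E)-iodoalkene from propargyl alcohol).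
3. Key disconnection: C3=C4, by desymmetrizing asymmetric ring-closing metathesis of 4-bromo-2-ethenylphenyl 3-methylpenta-1,4-dien-3-yl ether to (S)-6-bromo-2-ethenyl-2-methyl-2H-chromene.
4. The triene comes from 5-bromo-2-fluorobenzaldehyde by nucleophilic aromatic substitution with the alkoxide of 3-methylpenta-1,4-dien-3-ol (from ethyl acetate and vinylmagnesium bromide), then Wittig methylenation.
5. Ring order: rings A and C are purchased arenes; ring B is the only ring made (step 4).

Key step: step 4

Assumption: the sense of induction of the chiral molybdenum diolate on this new triene cannot be predicted with certainty; the enantiomer of the biphenolate complex is to be chosen, on the result of the first run, to deliver the (S)-chromene.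

**Step 1**
Reactants: 1 ethyl acetate; 2 vinylmagnesium bromide
Product: 4 3-methylpenta-1,4-dien-3-ol, via but-3-en-2-one 3 (not isolated)
Conditions: 2 (2.2 equiv), THF, 0 °C → rt; sat. aq. NH4Cl
Reagents that add atoms: none
Why: Double Grignard addition to an ester; the ketone formed after the first addition is more electrophilic than the ester and takes up the second vinyl group at once, so the symmetric tertiary divinyl carbinol should result (no stereocenter).

**Step 2**
Reactants: 4 3-methylpenta-1,4-dien-3-ol; 5 5-bromo-2-fluorobenzaldehyde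
Product: 7 5-bromo-2-[(3-methylpenta-1,4-dien-3-yl)oxy]benzaldehyde, via potassium 3-methylpenta-1,4-dien-3-olate 6 (not isolated)
Conditions: KH (1.1 equiv), THF, 0 °C; then 5 (1.0 equiv), THF, 0 °C → rt
Reagents that add atoms: none
Why: Nucleophilic aromatic substitution (addition–elimination through a Meisenheimer adduct) of the fluoride that is ortho to the formyl group and para to bromine by a non-enolisable tertiary alkoxide, whose addition to the aldehyde is reversible and unproductive; the product is to be kept below 40 °C and away from acid, because the tertiary bis-allylic aryl ether can ionise or undergo Claisen rearrangement.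

**Step 3**
Reactants: 7 5-bromo-2-[(3-methylpenta-1,4-dien-3-yl)oxy]benzaldehyde
Product: 8 4-bromo-2-ethenyl-1-[(3-methylpenta-1,4-dien-3-yl)oxy]benzene (achiral triene)
Conditions: Ph3PCH3Br, KOtBu, THF, 0 °C → rt
Reagents that add atoms: methyltriphenylphosphonium bromide, C[P+](c1ccccc1)(c1ccccc1)c1ccccc1.[Br-]
Why: Wittig methylenation of a non-enolisable aryl aldehyde, the ether carrying no acidic hydrogen next to oxygen; the triene is to be filtered through basic alumina, dried and degassed so that no aldehyde, phosphine oxide or water reaches the molybdenum catalyst.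

**Step 4**
Reactants: 8 4-bromo-2-ethenyl-1-[(3-methylpenta-1,4-dien-3-yl)oxy]benzene
Product: 9 (2S)-6-bromo-2-ethenyl-2-methyl-2H-chromene
Conditions: Mo(=N-2,6-iPr2C6H3)(=CHCMe2Ph)[3,3'-di-tert-butyl-5,5',6,6'-tetramethyl-1,1'-biphenyl-2,2'-diolate] (5 mol %, the appropriate enantiomer for (S)-9), C6H6 (0.1 M), 22 °C, N2, vented to remove ethene
Reagents that add atoms: none
Why: The neophylidene first exchanges at the unhindered styrenyl CH=CH2 to give a molybdenum benzylidene, which adds to one of the two enantiotopic vinyl groups on the carbinol carbon in a [2+2] cycloaddition; cycloreversion of the molybdacyclobutane creates C3=C4 and releases Mo=CH2, which re-enters the cycle at the styrene of the next molecule with loss of ethene. The closest known reaction type is the catalytic asymmetric ring-closing metathesis of prochiral trienes to unsaturated cyclic tertiary ethers with chiral molybdenum diolate alkylidenes, of which an aryl divinylcarbinyl ether is a new substrate. Ring B is closed as a six-membered ring by ring-closing metathesis between the styrenyl carbon (C4) and the inner carbon of one vinyl (C3), the new double bond lying inside the ring. The C2 stereocenter arises by catalyst-controlled enantiotopic-group selection: in the two diastereomeric molybdacyclobutanes the C2 methyl group and the spectator vinyl group compete for the open quadrant left by the biphenolate tert-butyl groups and the arylimido ligand. The step needs this group selectivity and ring closure in preference to cross-metathesis; the fully substituted, oxygen-bearing C2 shields both vinyls from intermolecular attack, so the catalyst should load at the styrene and the vinyl left in the product should be inert. Loss of ethene and the unstrained, conjugated chromene alkene should make the closure effectively irreversible, so the kinetic selectivity is expected to be retained.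

**Step 5**
Reactants: 10 propargyl alcohol (prop-2-yn-1-ol)
Product: 12 (E)-3-iodo-2-methylprop-2-en-1-ol, via dimethylaluminium (E)-3-(dimethylalumanyl)-2-methylprop-2-en-1-olate 11 (not isolated)
Conditions: Me3Al (3 equiv), Cp2ZrCl2 (0.25 equiv), CH2Cl2, 0 °C → rt; I2, THF, −30 → 0 °C; aq. K2CO3
Reagents that add atoms: trimethylaluminium, C[Al](C)C; iodine, II
Why: Negishi zirconium-catalysed carboalumination adds CH3 and aluminium syn across the alkyne with aluminium on the terminal carbon, and iodinolysis of the C–Al bond with retention then fixes the E geometry (iodine trans to CH2OH).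

**Step 6**
Reactants: 12 (E)-3-iodo-2-methylprop-2-en-1-ol
Product: 13 tert-butyl{[(2E)-3-iodo-2-methylprop-2-en-1-yl]oxy}dimethylsilane
Conditions: tBuMe2SiCl, imidazole, CH2Cl2, 0 °C → rt
Reagents that add atoms: tert-butyldimethylsilyl chloride, CC(C)(C)[Si](C)(C)Cl
Why: Standard silylation of a primary alcohol, which keeps the allylic hydroxyl from being activated by borane and palladium in the two coupling steps.

**Step 7**
Reactants: 9 (2S)-6-bromo-2-ethenyl-2-methyl-2H-chromene; 13 tert-butyl{[(2E)-3-iodo-2-methylprop-2-en-1-yl]oxy}dimethylsilane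
Product: 15 tert-butyl({(2E)-5-[(2S)-6-bromo-2-methyl-2H-chromen-2-yl]-2-methylpent-2-en-1-yl}oxy)dimethylsilane, via 9-{2-[(2S)-6-bromo-2-methyl-2H-chromen-2-yl]ethyl}-9-borabicyclo[3.3.1]nonane 14 (not isolated)
Conditions: 9-BBN (1.1 equiv), THF, 0 °C → rt; then 13 (1.2 equiv), PdCl2(dppf) (dppf = 1,1'-bis(diphenylphosphino)ferrocene, 5 mol %), Ph3As (5 mol %), Cs2CO3, DMF–H2O, rt, dark
Reagents that add atoms: none
Why: 9-BBN should add anti-Markovnikov to the monosubstituted C2 vinyl far faster than to the ring 1,2-disubstituted C3=C4, and the B-alkyl Suzuki–Miyaura coupling should then take place at the alkenyl C–I bond at room temperature with retention of the E geometry while the electron-rich aryl C–Br bond (para to the ring oxygen) stays intact; consuming the vinyl before any palladium is present also removes the tertiary allylic aryl ether that zerovalent palladium could ionise, so C2 is not put at risk.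

**Step 8**
Reactants: 16 2,3-dihydroxybenzaldehyde
Product: 17 2,3-bis[(triisopropylsilyl)oxy]benzaldehyde
Conditions: iPr3SiCl (2.5 equiv), imidazole, DMF, rt → 40 °C
Reagents that add atoms: triisopropylsilyl chloride, CC(C)[Si](Cl)(C(C)C)C(C)C
Why: Silylation of both phenols; aryl triisopropylsilyl ethers should survive the ylide and the aqueous phosphate of the later steps, where aryl tert-butyldimethylsilyl ethers would be at risk, and still leave with fluoride.

**Step 9**
Reactants: 17 2,3-bis[(triisopropylsilyl)oxy]benzaldehyde
Product: 18 1-ethenyl-2,3-bis[(triisopropylsilyl)oxy]benzene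
Conditions: Ph3PCH3Br (1.3 equiv), NaN(SiMe3)2 (1.2 equiv), THF, 0 °C → rt
Reagents that add atoms: methyltriphenylphosphonium bromide, C[P+](c1ccccc1)(c1ccccc1)c1ccccc1.[Br-]
Why: Wittig methylenation with a preformed ylide and a slight deficit of base, so that no free amide is left to attack the aryl silyl ethers.

**Step 10**
Reactants: 18 1-ethenyl-2,3-bis[(triisopropylsilyl)oxy]benzene; 15 tert-butyl({(2E)-5-[(2S)-6-bromo-2-methyl-2H-chromen-2-yl]-2-methylpent-2-en-1-yl}oxy)dimethylsilane
Product: 20 tert-butyl({(2E)-5-[(2S)-6-{2-[2,3-bis(triisopropylsilyloxy)phenyl]ethyl}-2-methyl-2H-chromen-2-yl]-2-methylpent-2-en-1-yl}oxy)dimethylsilane, via 9-{2-[2,3-bis(triisopropylsilyloxy)phenyl]ethyl}-9-borabicyclo[3.3.1]nonane 19 (not isolated)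
Conditions: 18 (1.5 equiv), 9-BBN (1.4 equiv), THF, rt; then 15, Pd(OAc)2 (5 mol %), SPhos (2-dicyclohexylphosphino-2',6'-dimethoxybiphenyl, 10 mol %), aq. K3PO4, THF, 50 °C, dark
Reagents that add atoms: none
Why: Hydroboration of the styrene places boron on the terminal carbon, and the B-alkyl Suzuki–Miyaura coupling, run with an electron-rich biarylphosphine that eases oxidative addition into the electron-rich C–Br bond, should form the C6–CH2 bond; the styrene is in excess so no B–H is left for the other alkenes, and 50 °C in the dark is well below the conditions of electrocyclic ring opening that would racemise the 2H-chromene.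

**Step 11**
Reactants: 20 tert-butyl({(2E)-5-[(2S)-6-{2-[2,3-bis(triisopropylsilyloxy)phenyl]ethyl}-2-methyl-2H-chromen-2-yl]-2-methylpent-2-en-1-yl}oxy)dimethylsilane
Product: 21 3-{2-[(2S)-2-[(3E)-5-hydroxy-4-methylpent-3-en-1-yl]-2-methyl-2H-chromen-6-yl]ethyl}benzene-1,2-diol (CNP0267525.1)
Conditions: Bu4NF (4 equiv), AcOH (4 equiv), THF, 0 °C → rt, Ar, dark
Reagents that add atoms: none
Why: Fluoride-induced cleavage of the two aryl silyl ethers and the primary silyl ether in one operation; the acetic acid buffer keeps the catechol protonated so that it is not air-oxidised as the catecholate, and no bond at C2 or at the E-alkene is touched.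

**Compound list**

1 | ethyl acetate | CCOC(C)=O | starting material
2 | vinylmagnesium bromide | C=C[Mg]Br | starting material
3 | but-3-en-2-one | CC(=O)C=C | intermediate
4 | 3-methylpenta-1,4-dien-3-ol | C=CC(C)(O)C=C | intermediate
5 | 5-bromo-2-fluorobenzaldehyde | O=Cc1cc(Br)ccc1F | starting material
6 | potassium 3-methylpenta-1,4-dien-3-olate | [K+].[O-]C(C)(C=C)C=C | intermediate
7 | 5-bromo-2-[(3-methylpenta-1,4-dien-3-yl)oxy]benzaldehyde | C=CC(C)(C=C)Oc1ccc(Br)cc1C=O | intermediate
8 | 4-bromo-2-ethenyl-1-[(3-methylpenta-1,4-dien-3-yl)oxy]benzene | C=CC(C)(C=C)Oc1ccc(Br)cc1C=C | intermediate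
9 | (2S)-6-bromo-2-ethenyl-2-methyl-2H-chromene | C=C[C@@]1(C)C=Cc2cc(Br)ccc2O1 | intermediate
10 | propargyl alcohol (prop-2-yn-1-ol) | C#CCO | starting material
11 | dimethylaluminium (E)-3-(dimethylalumanyl)-2-methylprop-2-en-1-olate | C[Al](C)/C=C(\C)CO[Al](C)C | intermediate
12 | (E)-3-iodo-2-methylprop-2-en-1-ol | I/C=C(\C)CO | intermediate
13 | tert-butyl{[(2E)-3-iodo-2-methylprop-2-en-1-yl]oxy}dimethylsilane | I/C=C(\C)CO[Si](C)(C)C(C)(C)C | intermediate
14 | 9-{2-[(2S)-6-bromo-2-methyl-2H-chromen-2-yl]ethyl}-9-borabicyclo[3.3.1]nonane | B1(CC[C@@]2(C)C=Cc3cc(Br)ccc3O2)C4CCCC1CCC4 | intermediate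
15 | tert-butyl({(2E)-5-[(2S)-6-bromo-2-methyl-2H-chromen-2-yl]-2-methylpent-2-en-1-yl}oxy)dimethylsilane | C/C(=C\CC[C@@]1(C)C=Cc2cc(Br)ccc2O1)CO[Si](C)(C)C(C)(C)C | intermediate
16 | 2,3-dihydroxybenzaldehyde | O=Cc1cccc(O)c1O | starting material
17 | 2,3-bis[(triisopropylsilyl)oxy]benzaldehyde | O=Cc1cccc(O[Si](C(C)C)(C(C)C)C(C)C)c1O[Si](C(C)C)(C(C)C)C(C)C | intermediate
18 | 1-ethenyl-2,3-bis[(triisopropylsilyl)oxy]benzene | C=Cc1cccc(O[Si](C(C)C)(C(C)C)C(C)C)c1O[Si](C(C)C)(C(C)C)C(C)C | intermediate
19 | 9-{2-[2,3-bis(triisopropylsilyloxy)phenyl]ethyl}-9-borabicyclo[3.3.1]nonane | B1(CCc2cccc(O[Si](C(C)C)(C(C)C)C(C)C)c2O[Si](C(C)C)(C(C)C)C(C)C)C3CCCC1CCC3 | intermediate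
20 | tert-butyl({(2E)-5-[(2S)-6-{2-[2,3-bis(triisopropylsilyloxy)phenyl]ethyl}-2-methyl-2H-chromen-2-yl]-2-methylpent-2-en-1-yl}oxy)dimethylsilane | C/C(=C\CC[C@@]1(C)C=Cc2cc(CCc3cccc(O[Si](C(C)C)(C(C)C)C(C)C)c3O[Si](C(C)C)(C(C)C)C(C)C)ccc2O1)CO[Si](C)(C)C(C)(C)C | intermediate
21 | 3-{2-[(2S)-2-[(3E)-5-hydroxy-4-methylpent-3-en-1-yl]-2-methyl-2H-chromen-6-yl]ethyl}benzene-1,2-diol | C/C(=C\CC[C@@]1(C)C=Cc2cc(CCc3cccc(O)c3O)ccc2O1)CO | target

**Step count**

Total step count: 11. Longest linear sequence: 7 steps (steps 1, 2, 3, 4, 7, 10, 11).

**Steps most likely to fail**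

Step 4. The catalyst may discriminate poorly between the two enantiotopic vinyls in the metallacycle-forming event, or it may turn over slowly if the benzylidene is held back by the neighbouring ether oxygen or is quenched by trace protic or carbonyl impurities. The fallback gives up catalyst control for resolution. It sets out from 8, which is closed with the achiral second-generation Grubbs catalyst RuCl2(=CHPh)(PCy3)[1,3-dimesitylimidazolidin-2-ylidene] in CH2Cl2 at room temperature to racemic 6-bromo-2-ethenyl-2-methyl-2H-chromene F1. The enantiomers are then separated by preparative chromatography on a cellulose tris(3,5-dimethylphenylcarbamate) phase. The (S)-enantiomer is collected, its configuration to be assigned by anomalous-dispersion crystallography of a crystalline derivative or by circular dichroism against calculation, and the route is rejoined at 9.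

Step 7. Oxidative addition at the aryl C–Br bond may compete with that at the alkenyl C–I bond, so that the alkylborane of one molecule couples with the bromide of another (oligomerisation), or hydroboration may stray to C3=C4. The fallback reverses the order of the two couplings so that no C–Br bond is present when the alkenyl iodide is coupled. It sets out from 9, which is coupled with borane 19 (Pd(OAc)2, SPhos, aq. K3PO4, THF, 40 °C) to give (2S)-6-{2-[2,3-bis(triisopropylsilyloxy)phenyl]ethyl}-2-ethenyl-2-methyl-2H-chromene F2. Its vinyl group is then hydroborated with 9-BBN to 9-{2-[(2S)-6-{2-[2,3-bis(triisopropylsilyloxy)phenyl]ethyl}-2-methyl-2H-chromen-2-yl]ethyl}-9-borabicyclo[3.3.1]nonane F3 (not isolated), which is coupled with 13 under the conditions of step 7, and the route is rejoined at 20. In this order the tertiary allylic aryl ether meets zerovalent palladium once, so the enantiomeric purity has to be checked after the first coupling.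

Step 2. The hindered alkoxide may attack the formyl carbon and pass on hydride (Cannizzaro- or Tishchenko-type loss of aldehyde) instead of displacing fluoride, or the formyl-activated ether may ionise or rearrange during isolation. The fallback replaces the aldehyde by a nitrile, which activates the fluoride without offering a carbonyl. It sets out from 4, whose alkoxide 6 is combined with commercial 5-bromo-2-fluorobenzonitrile (THF, 0 °C → rt) to give 5-bromo-2-[(3-methylpenta-1,4-dien-3-yl)oxy]benzonitrile F4. Reduction with iBu2AlH in toluene at −78 °C and buffered hydrolysis of the aldimine (aq. potassium sodium tartrate, then dilute citric acid) should give the aldehyde, and the route is rejoined at 7.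

**Further compounds**

F1 | step 4 | racemic 6-bromo-2-ethenyl-2-methyl-2H-chromene | C=CC1(C)C=Cc2cc(Br)ccc2O1
F2 | step 7 | (2S)-6-{2-[2,3-bis(triisopropylsilyloxy)phenyl]ethyl}-2-ethenyl-2-methyl-2H-chromene | C=C[C@@]1(C)C=Cc2cc(CCc3cccc(O[Si](C(C)C)(C(C)C)C(C)C)c3O[Si](C(C)C)(C(C)C)C(C)C)ccc2O1
F3 | step 7 | 9-{2-[(2S)-6-{2-[2,3-bis(triisopropylsilyloxy)phenyl]ethyl}-2-methyl-2H-chromen-2-yl]ethyl}-9-borabicyclo[3.3.1]nonane | B1(CC[C@@]2(C)C=Cc3cc(CCc4cccc(O[Si](C(C)C)(C(C)C)C(C)C)c4O[Si](C(C)C)(C(C)C)C(C)C)ccc3O2)C5CCCC1CCC5
F4 | step 2 | 5-bromo-2-[(3-methylpenta-1,4-dien-3-yl)oxy]benzonitrile | C=CC(C)(C=C)Oc1ccc(Br)cc1C#N
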